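**Retrosynthetic overview**
1. Last bonds: the quinone of rings A and B is unveiled from its 1,4-dimethyl ether; before that, the tail beyond Cx and the C13'–C14' bond are made by copper-catalysed sp3–sp3 couplings, which divide the target into ring C iodide 13 and chain chloride 30.
2. Feature on which the plan rests: ring C (Ca bearing C14', Cb, Cc, Cd bearing the methine Cx, Ce between Cd and Ca) carries carbon substituents only at Ca and Cd, 1,3 and cis. This is the pattern of a cyclopent-1-ene-1,4-diester, the (3+2) adduct of an allenoate (Ca, Cb, Cc) and an acrylate (Cd, Ce).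
3. Ring C: chiral-phosphine (3+2) annulation of 1 and 2 makes Ca–Ce and Cc–Cd and sets Cd; hydrogenation sets Ca; the Cd ester goes via a β-keto ester and its (Z)-enol triflate to the (E)-β-methyl enoate, whose copper hydride reduction sets Cx; the Ca ester becomes CH2I (C14').
4. Chain C1'–C13': (S)-1-bromo-5-chloro-3-methylpentane serves twice (C1'–C5' and C9'–C13') around (S)-1-bromo-3-chloro-2-methylpropane (C6'–C8'); bromide reacts, chloride waits as latent Grignard reagent; the arene is joined by Negishi coupling.
5. Ring order: rings A and B are bought with menadione and only masked; ring C is the single ring built, in step 1.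

Key step: step 1

Remark: chain carbons are C1'–C14' counted from the quinone; methyl hydrogen (R)-3-methylglutarate 18 and (S)-3-bromo-2-methylpropan-1-ol 23 are assumed to be bought enantiopure; the catalyst antipodes in steps 1 and 7 are those that give the stated configurations, to be confirmed in a trial run.

Step 1
Reactants: 1 ethyl buta-2,3-dienoate; 2 tert-butyl acrylate
Product: 3 4-tert-butyl 1-ethyl (4S)-cyclopent-1-ene-1,4-dicarboxylate
Conditions: enantiopure 2,5-diisopropyl-7-phenyl-7-phosphabicyclo[2.2.1]heptane (10 mol%; antipode that gives (S)-3), toluene, 0 °C, slow addition of 1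
Reagents that add atoms: none
Why: The phosphine adds to the central carbon of allenoate 1, and the ester-bearing α-carbon of the resulting zwitterion attacks the β-carbon of acrylate 2 (Ca–Ce); the new ester enolate carbon then closes onto the γ-carbon of the vinylphosphonium (Cc–Cd), and proton shift with loss of the phosphine leaves the conjugated cyclopentene. The reaction type is the known enantioselective phosphine-catalysed (3+2) annulation of 2,3-butadienoates with acrylates. Ring C closes stepwise, the second bond formation being formally a 5-endo-trig attack of the enolate on the phosphonium-activated alkene. The only new stereocenter, Cd, is fixed during the C–C bond formations inside the chiral pocket of the rigid C2-symmetric bicyclic phosphine, so the catalyst antipode decides its sense. The step needs α- over γ-addition (1,3- and not 1,2-diester) and high facial selectivity at Cd; the ester on the allenoate α-carbon makes that terminus the more nucleophilic one, and the bulky tert-butyl ester of 2 together with the hindered phosphine should reinforce both. The two esters stay distinguishable, so the Ca ester carbon can later become C14' and the Cd ester carbon Cx.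

Step 2
Reactants: 3 4-tert-butyl 1-ethyl (4S)-cyclopent-1-ene-1,4-dicarboxylate
Product: 4 1-tert-butyl 3-ethyl (1S,3R)-cyclopentane-1,3-dicarboxylate
Conditions: H2 (1 atm), 10% Pd/C, EtOAc, rt
Reagents that add atoms: none
Why: Heterogeneous syn-hydrogenation of the trisubstituted enoate should deliver hydrogen to the ring face opposite the tert-butyl ester at Cd, which places the Ca ester cis to it and sets Ca as R by substrate control.

Step 3
Reactants: 4 1-tert-butyl 3-ethyl (1S,3R)-cyclopentane-1,3-dicarboxylate
Product: 5 (1S,3R)-3-(ethoxycarbonyl)cyclopentane-1-carboxylic acid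
Conditions: CF3CO2H, CH2Cl2, 0 °C to rt
Reagents that add atoms: none
Why: Acidolysis of the tert-butyl ester (loss of 2-methylpropene from the protonated ester) leaves the ethyl ester and both ring stereocenters untouched.

Step 4
Reactants: 5 (1S,3R)-3-(ethoxycarbonyl)cyclopentane-1-carboxylic acid
Product: 8 ethyl (1R,3S)-3-(3-tert-butoxy-3-oxopropanoyl)cyclopentane-1-carboxylate, via acyl imidazolide 6 (not isolated), via acylmalonate half-acid 7 (not isolated)
Conditions: 1,1'-carbonyldiimidazole, THF, rt; then Mg(O2CCH2CO2t-Bu)2, THF, rt to 45 °C; 1 M HCl work-up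
Reagents that add atoms: 1,1'-carbonyldiimidazole, O=C(n1ccnc1)n1ccnc1 (imidazolyl group kept only in intermediate 6); magnesium bis(3-tert-butoxy-3-oxopropanoate), [Mg+2].[O-]C(=O)CC(=O)OC(C)(C)C.[O-]C(=O)CC(=O)OC(C)(C)C
Why: The acyl imidazolide acylates the magnesium enolate of the malonate half-ester (decarboxylative Claisen-type acylation) and the acylmalonate loses CO2 on work-up, all under near-neutral conditions that should leave Cd and the Ca ethyl ester untouched.

Step 5
Reactants: 8 ethyl (1R,3S)-3-(3-tert-butoxy-3-oxopropanoyl)cyclopentane-1-carboxylate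
Product: 9 tert-butyl (2Z)-3-[(1S,3R)-3-(ethoxycarbonyl)cyclopentyl]-3-[(trifluoromethanesulfonyl)oxy]prop-2-enoate
Conditions: (CF3SO2)2O, LiOSO2CF3, Et3N, CH2Cl2, 0 °C
Reagents that add atoms: trifluoromethanesulfonic anhydride, O=S(=O)(OS(=O)(=O)C(F)(F)F)C(F)(F)F
Why: The lithium-chelated (Z)-enolate of the β-keto ester is trapped on oxygen (stereoselective enol triflate formation), which places the triflate cis to the ester, and since only the doubly activated CH2 is deprotonated Cd cannot epimerise.

Step 6
Reactants: 9 tert-butyl (2Z)-3-[(1S,3R)-3-(ethoxycarbonyl)cyclopentyl]-3-[(trifluoromethanesulfonyl)oxy]prop-2-enoate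
Product: 10 tert-butyl (2E)-3-[(1S,3R)-3-(ethoxycarbonyl)cyclopentyl]but-2-enoate
Conditions: MeMgBr, Fe(acac)3 (5 mol%), THF/NMP, −30 °C
Reagents that add atoms: methylmagnesium bromide, C[Mg]Br
Why: Iron-catalysed cross-coupling of the alkenyl triflate with the methyl Grignard reagent replaces triflate by methyl with retention of geometry, so the (Z)-triflate gives the (E)-enoate with ring C trans to the ester, and the coupling is much faster than attack on either ester.

Step 7
Reactants: 10 tert-butyl (2E)-3-[(1S,3R)-3-(ethoxycarbonyl)cyclopentyl]but-2-enoate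
Product: 11 tert-butyl (3R)-3-[(1S,3R)-3-(ethoxycarbonyl)cyclopentyl]butanoate
Conditions: Cu(OAc)2 (5 mol%), (R)-DTBM-SEGPHOS (5.5 mol%; antipode to be confirmed on a model enoate), (EtO)2MeSiH, t-BuOH, toluene, 0 °C to rt
Reagents that add atoms: none
Why: Ligand-controlled asymmetric 1,4-reduction by a copper hydride (conjugate hydrosilylation, then protonation by t-BuOH) should add hydride to the Re face of the β-carbon of the geometrically pure (E)-enoate and set Cx as R, the ligand antipode being the one that turns (E)-ethyl 3-phenylbut-2-enoate into (R)-ethyl 3-phenylbutanoate, while the saturated ethyl ester is inert.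

Step 8
Reactants: 11 tert-butyl (3R)-3-[(1S,3R)-3-(ethoxycarbonyl)cyclopentyl]butanoate
Product: 12 tert-butyl (3R)-3-[(1S,3R)-3-(hydroxymethyl)cyclopentyl]butanoate
Conditions: LiBH4, THF, 0 °C to rt
Reagents that add atoms: none
Why: LiBH4 reduces the ethyl ester chemoselectively (ester reduction) because the hindered tert-butyl ester reacts far more slowly, giving the C14' carbinol without touching any stereocenter.

Step 9
Reactants: 12 tert-butyl (3R)-3-[(1S,3R)-3-(hydroxymethyl)cyclopentyl]butanoate
Product: 13 tert-butyl (3R)-3-[(1S,3R)-3-(iodomethyl)cyclopentyl]butanoate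
Conditions: I2, PPh3, imidazole, CH2Cl2, 0 °C to rt
Reagents that add atoms: iodine, [I][I]
Why: Appel-type iodination converts the primary alcohol into the iodide by SN2 displacement of the oxyphosphonium under near-neutral conditions that the tert-butyl ester tolerates.

Step 10
Reactants: 14 menadione (2-methylnaphthalene-1,4-dione)
Product: 16 1,4-dimethoxy-2-methylnaphthalene, via menadiol 15 (not isolated)
Conditions: Na2S2O4, n-Bu4NBr (cat.), THF/H2O, rt; then aq. KOH, Me2SO4, rt
Reagents that add atoms: dimethyl sulfate, COS(=O)(=O)OC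
Why: Reduction of the quinone to the hydroquinone followed in the same flask by double Williamson O-methylation masks rings A and B as a dimethyl ether that is stable to bases and organometallic reagents but can be oxidised back at the end.

Step 11
Reactants: 16 1,4-dimethoxy-2-methylnaphthalene
Product: 17 2-bromo-1,4-dimethoxy-3-methylnaphthalene
Conditions: Br2, CH2Cl2, 0 °C
Reagents that add atoms: bromine, BrBr
Why: Electrophilic aromatic bromination goes to C3, the only free position of the doubly methoxy-activated ring.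

Step 12
Reactants: 18 (3R)-5-methoxy-3-methyl-5-oxopentanoic acid
Product: 19 methyl (3R)-5-hydroxy-3-methylpentanoate
Conditions: BH3·SMe2, THF, −10 °C to rt; MeOH quench
Reagents that add atoms: none
Why: Borane reduces the free carboxylic acid via its acyloxyborane much faster than the methyl ester (chemoselective acid reduction), and the stereocenter is not involved.

Step 13
Reactants: 19 methyl (3R)-5-hydroxy-3-methylpentanoate
Product: 20 methyl (3S)-5-bromo-3-methylpentanoate
Conditions: CBr4, PPh3, CH2Cl2, 0 °C
Reagents that add atoms: tetrabromomethane, BrC(Br)(Br)Br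
Why: Appel bromination replaces the primary hydroxyl by bromide (SN2 on the oxyphosphonium) under neutral conditions that leave the ester intact and forestall lactonisation.

Step 14
Reactants: 20 methyl (3S)-5-bromo-3-methylpentanoate
Product: 21 (3S)-5-bromo-3-methylpentan-1-ol
Conditions: i-Bu2AlH, CH2Cl2, −78 to 0 °C
Reagents that add atoms: none
Why: The aluminium hydride reduces the ester to the primary alcohol at low temperature (ester reduction) without reducing the primary alkyl bromide.

Step 15
Reactants: 21 (3S)-5-bromo-3-methylpentan-1-ol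
Product: 22 (3S)-1-bromo-5-chloro-3-methylpentane
Conditions: PPh3, N-chlorosuccinimide, CH2Cl2, 0 °C to rt
Reagents that add atoms: N-chlorosuccinimide, O=C1CCC(=O)N1Cl
Why: Appel-type chlorination replaces the hydroxyl by chloride under mild conditions, giving a building block whose ends differ in reactivity and whose chirality rests only on that difference.

Step 16
Reactants: 23 (2S)-3-bromo-2-methylpropan-1-ol
Product: 24 (2S)-1-bromo-3-chloro-2-methylpropane
Conditions: PPh3, N-chlorosuccinimide, CH2Cl2, 0 °C to rt
Reagents that add atoms: N-chlorosuccinimide, O=C1CCC(=O)N1Cl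
Why: The same Appel-type chlorination turns the purchased bromo alcohol into the C6'–C8' unit with a reactive bromide end and a dormant chloride end, the stereocenter (future C7') being untouched.

Step 17
Reactants: 22 (3S)-1-bromo-5-chloro-3-methylpentane; 17 2-bromo-1,4-dimethoxy-3-methylnaphthalene
Product: 26 2-[(3R)-5-chloro-3-methylpentyl]-1,4-dimethoxy-3-methylnaphthalene, via alkylzinc bromide 25 (not isolated)
Conditions: Zn dust, LiCl, THF, 50 °C; then 17, Pd(OAc)2 (2 mol%), SPhos (4 mol%), THF, 60 °C
Reagents that add atoms: zinc, [Zn] (kept only in intermediate 25)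
Why: Zinc inserts into the C–Br bond only, and the primary alkylzinc bromide undergoes Negishi coupling with the hindered, electron-rich aryl bromide under a bulky biarylphosphine palladium catalyst without touching the alkyl chloride or C3'.

Step 18
Reactants: 26 2-[(3R)-5-chloro-3-methylpentyl]-1,4-dimethoxy-3-methylnaphthalene; 24 (2S)-1-bromo-3-chloro-2-methylpropane
Product: 28 2-[(3S,7R)-8-chloro-3,7-dimethyloctyl]-1,4-dimethoxy-3-methylnaphthalene, via Grignard reagent 27 (not isolated)
Conditions: Mg turnings, THF, reflux; then 24, Li2CuCl4 (3 mol%), NMP, THF, 0 °C to rt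
Reagents that add atoms: magnesium, [Mg] (kept only in intermediate 27)
Why: The alkyl chloride is turned into its Grignard reagent, which under copper catalysis couples (sp3–sp3 cross-coupling) at the bromide end of 24 only, alkyl chlorides being inert under these conditions, so C7' enters with its configuration intact.

Step 19
Reactants: 28 2-[(3S,7R)-8-chloro-3,7-dimethyloctyl]-1,4-dimethoxy-3-methylnaphthalene; 22 (3S)-1-bromo-5-chloro-3-methylpentane
Product: 30 2-[(3S,7R,11R)-13-chloro-3,7,11-trimethyltridecyl]-1,4-dimethoxy-3-methylnaphthalene, via Grignard reagent 29 (not isolated)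
Conditions: Mg turnings, THF, reflux; then 22, Li2CuCl4 (3 mol%), NMP, THF, 0 °C to rt
Reagents that add atoms: magnesium, [Mg] (kept only in intermediate 29)
Why: A second copper-catalysed sp3–sp3 coupling of the chloride-derived Grignard reagent at the bromide end of 22 adds C9'–C13' with C11' preformed and leaves a terminal chloride for the next Grignard formation.

Step 20
Reactants: 30 2-[(3S,7R,11R)-13-chloro-3,7,11-trimethyltridecyl]-1,4-dimethoxy-3-methylnaphthalene; 13 tert-butyl (3R)-3-[(1S,3R)-3-(iodomethyl)cyclopentyl]butanoate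
Product: 32 tert-butyl (3R)-3-[(1S,3R)-3-[(4R,8S,12S)-14-(1,4-dimethoxy-3-methylnaphthalen-2-yl)-4,8,12-trimethyltetradecyl]cyclopentyl]butanoate, via Grignard reagent 31 (not isolated)
Conditions: Mg turnings, THF, reflux; then 13, Li2CuCl4 (5 mol%), NMP, THF, 0 °C
Reagents that add atoms: magnesium, [Mg] (kept only in intermediate 31)
Why: Copper-catalysed sp3–sp3 cross-coupling of the primary Grignard reagent with the primary iodide forms the C13'–C14' bond at a temperature at which the hindered tert-butyl ester should survive, and no stereocenter is touched.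

Step 21
Reactants: 32 tert-butyl (3R)-3-[(1S,3R)-3-[(4R,8S,12S)-14-(1,4-dimethoxy-3-methylnaphthalen-2-yl)-4,8,12-trimethyltetradecyl]cyclopentyl]butanoate
Product: 33 (3R)-3-[(1S,3R)-3-[(4R,8S,12S)-14-(1,4-dimethoxy-3-methylnaphthalen-2-yl)-4,8,12-trimethyltetradecyl]cyclopentyl]butan-1-ol
Conditions: LiAlH4, THF, 0 °C to rt
Reagents that add atoms: none
Why: LiAlH4 reduces the tert-butyl ester to the primary alcohol (ester reduction) while the aryl methyl ethers and the saturated chain are inert.

Step 22
Reactants: 33 (3R)-3-[(1S,3R)-3-[(4R,8S,12S)-14-(1,4-dimethoxy-3-methylnaphthalen-2-yl)-4,8,12-trimethyltetradecyl]cyclopentyl]butan-1-ol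
Product: 34 (3R)-3-[(1S,3R)-3-[(4R,8S,12S)-14-(1,4-dimethoxy-3-methylnaphthalen-2-yl)-4,8,12-trimethyltetradecyl]cyclopentyl]butyl 4-methylbenzenesulfonate
Conditions: TsCl, Et3N, DMAP (cat.), CH2Cl2, 0 °C to rt
Reagents that add atoms: 4-methylbenzenesulfonyl chloride, Cc1ccc(cc1)S(Cl)(=O)=O
Why: Sulfonylation of the unhindered primary alcohol (tosylation) installs the leaving group for the last C–C coupling.

Step 23
Reactants: 34 (3R)-3-[(1S,3R)-3-[(4R,8S,12S)-14-(1,4-dimethoxy-3-methylnaphthalen-2-yl)-4,8,12-trimethyltetradecyl]cyclopentyl]butyl 4-methylbenzenesulfonate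
Product: 35 1,4-dimethoxy-2-methyl-3-[(3S,7S,11R)-3,7,11-trimethyl-14-[(1R,3S)-3-[(2R)-6-methylheptan-2-yl]cyclopentyl]tetradecyl]naphthalene
Conditions: i-BuMgBr, Li2CuCl4 (5 mol%), THF, −78 °C to rt
Reagents that add atoms: isobutylmagnesium bromide, CC(C)C[Mg]Br
Why: Copper-catalysed sp3–sp3 coupling of the primary tosylate with the isobutyl Grignard reagent completes the 6-methylheptan-2-yl tail, and Cx, two bonds from the reacting carbon, is not affected.

Step 24
Reactants: 35 1,4-dimethoxy-2-methyl-3-[(3S,7S,11R)-3,7,11-trimethyl-14-[(1R,3S)-3-[(2R)-6-methylheptan-2-yl]cyclopentyl]tetradecyl]naphthalene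
Product: 36 2-methyl-3-[(3S,7S,11R)-3,7,11-trimethyl-14-[(1R,3S)-3-[(2R)-6-methylheptan-2-yl]cyclopentyl]tetradecyl]naphthalene-1,4-dione
Conditions: (NH4)2Ce(NO3)6, MeCN/CH2Cl2/H2O, 0 °C
Reagents that add atoms: water, O
Why: The cerium oxidant removes two electrons from the electron-rich 1,4-dimethoxyarene, water adds at the two ipso carbons and methanol leaves (oxidative demethylation), which unveils the 1,4-naphthoquinone of rings A and B without touching the saturated chain.

**Compound list**
1 | ethyl buta-2,3-dienoate | C=C=CC(=O)OCC | starting material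
2 | tert-butyl acrylate | C=CC(=O)OC(C)(C)C | starting material
3 | 4-tert-butyl 1-ethyl (4S)-cyclopent-1-ene-1,4-dicarboxylate | CCOC(=O)C1=CC[C@H](C(=O)OC(C)(C)C)C1 | intermediate
4 | 1-tert-butyl 3-ethyl (1S,3R)-cyclopentane-1,3-dicarboxylate | CCOC(=O)[C@@H]1CC[C@H](C(=O)OC(C)(C)C)C1 | intermediate
5 | (1S,3R)-3-(ethoxycarbonyl)cyclopentane-1-carboxylic acid | CCOC(=O)[C@@H]1CC[C@H](C(=O)O)C1 | intermediate
6 | ethyl (1R,3S)-3-(1H-imidazole-1-carbonyl)cyclopentane-1-carboxylate (not isolated) | CCOC(=O)[C@@H]1CC[C@H](C(=O)n2ccnc2)C1 | intermediate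
7 | 2-(tert-butoxycarbonyl)-3-[(1S,3R)-3-(ethoxycarbonyl)cyclopentyl]-3-oxopropanoic acid (not isolated; present as its magnesium chelate, labile at the malonyl carbon) | CCOC(=O)[C@@H]1CC[C@H](C(=O)C(C(=O)O)C(=O)OC(C)(C)C)C1 | intermediate
8 | ethyl (1R,3S)-3-(3-tert-butoxy-3-oxopropanoyl)cyclopentane-1-carboxylate | CCOC(=O)[C@@H]1CC[C@H](C(=O)CC(=O)OC(C)(C)C)C1 | intermediate
9 | tert-butyl (2Z)-3-[(1S,3R)-3-(ethoxycarbonyl)cyclopentyl]-3-[(trifluoromethanesulfonyl)oxy]prop-2-enoate | CCOC(=O)[C@@H]1CC[C@H](/C(OS(=O)(=O)C(F)(F)F)=C/C(=O)OC(C)(C)C)C1 | intermediate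
10 | tert-butyl (2E)-3-[(1S,3R)-3-(ethoxycarbonyl)cyclopentyl]but-2-enoate | CCOC(=O)[C@@H]1CC[C@H](/C(C)=C/C(=O)OC(C)(C)C)C1 | intermediate
11 | tert-butyl (3R)-3-[(1S,3R)-3-(ethoxycarbonyl)cyclopentyl]butanoate | CCOC(=O)[C@@H]1CC[C@H]([C@H](C)CC(=O)OC(C)(C)C)C1 | intermediate
12 | tert-butyl (3R)-3-[(1S,3R)-3-(hydroxymethyl)cyclopentyl]butanoate | OC[C@@H]1CC[C@H]([C@H](C)CC(=O)OC(C)(C)C)C1 | intermediate
13 | tert-butyl (3R)-3-[(1S,3R)-3-(iodomethyl)cyclopentyl]butanoate | IC[C@@H]1CC[C@H]([C@H](C)CC(=O)OC(C)(C)C)C1 | intermediate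
14 | menadione (2-methylnaphthalene-1,4-dione) | CC1=CC(=O)c2ccccc2C1=O | starting material
15 | menadiol (2-methylnaphthalene-1,4-diol; not isolated) | Cc1cc(O)c2ccccc2c1O | intermediate
16 | 1,4-dimethoxy-2-methylnaphthalene | COc1cc(C)c(OC)c2ccccc12 | intermediate
17 | 2-bromo-1,4-dimethoxy-3-methylnaphthalene | COc1c(Br)c(C)c(OC)c2ccccc12 | intermediate
18 | (3R)-5-methoxy-3-methyl-5-oxopentanoic acid (methyl hydrogen (R)-3-methylglutarate) | COC(=O)C[C@H](C)CC(=O)O | starting material
19 | methyl (3R)-5-hydroxy-3-methylpentanoate | COC(=O)C[C@H](C)CCO | intermediate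
20 | methyl (3S)-5-bromo-3-methylpentanoate | COC(=O)C[C@H](C)CCBr | intermediate
21 | (3S)-5-bromo-3-methylpentan-1-ol | OCC[C@H](C)CCBr | intermediate
22 | (3S)-1-bromo-5-chloro-3-methylpentane | ClCC[C@H](C)CCBr | intermediate
23 | (2S)-3-bromo-2-methylpropan-1-ol | BrC[C@@H](C)CO | starting material
24 | (2S)-1-bromo-3-chloro-2-methylpropane | BrC[C@@H](C)CCl | intermediate
25 | bromo[(3S)-5-chloro-3-methylpentyl]zinc (not isolated) | ClCC[C@H](C)CC[Zn]Br | intermediate
26 | 2-[(3R)-5-chloro-3-methylpentyl]-1,4-dimethoxy-3-methylnaphthalene | COc1c(C)c(CC[C@@H](C)CCCl)c(OC)c2ccccc12 | intermediate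
27 | chloro[(3R)-5-(1,4-dimethoxy-3-methylnaphthalen-2-yl)-3-methylpentyl]magnesium (not isolated) | COc1c(C)c(CC[C@@H](C)CC[Mg]Cl)c(OC)c2ccccc12 | intermediate
28 | 2-[(3S,7R)-8-chloro-3,7-dimethyloctyl]-1,4-dimethoxy-3-methylnaphthalene | COc1c(C)c(CC[C@@H](C)CCC[C@@H](C)CCl)c(OC)c2ccccc12 | intermediate
29 | chloro[(2R,6S)-8-(1,4-dimethoxy-3-methylnaphthalen-2-yl)-2,6-dimethyloctyl]magnesium (not isolated) | COc1c(C)c(CC[C@@H](C)CCC[C@@H](C)C[Mg]Cl)c(OC)c2ccccc12 | intermediate
30 | 2-[(3S,7R,11R)-13-chloro-3,7,11-trimethyltridecyl]-1,4-dimethoxy-3-methylnaphthalene | COc1c(C)c(CC[C@@H](C)CCC[C@@H](C)CCC[C@@H](C)CCCl)c(OC)c2ccccc12 | intermediate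
31 | chloro[(3R,7R,11S)-13-(1,4-dimethoxy-3-methylnaphthalen-2-yl)-3,7,11-trimethyltridecyl]magnesium (not isolated) | COc1c(C)c(CC[C@@H](C)CCC[C@@H](C)CCC[C@@H](C)CC[Mg]Cl)c(OC)c2ccccc12 | intermediate
32 | tert-butyl (3R)-3-[(1S,3R)-3-[(4R,8S,12S)-14-(1,4-dimethoxy-3-methylnaphthalen-2-yl)-4,8,12-trimethyltetradecyl]cyclopentyl]butanoate | COc1c(C)c(CC[C@@H](C)CCC[C@@H](C)CCC[C@@H](C)CCC[C@@H]3CC[C@H]([C@H](C)CC(=O)OC(C)(C)C)C3)c(OC)c2ccccc12 | intermediate
33 | (3R)-3-[(1S,3R)-3-[(4R,8S,12S)-14-(1,4-dimethoxy-3-methylnaphthalen-2-yl)-4,8,12-trimethyltetradecyl]cyclopentyl]butan-1-ol | COc1c(C)c(CC[C@@H](C)CCC[C@@H](C)CCC[C@@H](C)CCC[C@@H]3CC[C@H]([C@H](C)CCO)C3)c(OC)c2ccccc12 | intermediate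
34 | (3R)-3-[(1S,3R)-3-[(4R,8S,12S)-14-(1,4-dimethoxy-3-methylnaphthalen-2-yl)-4,8,12-trimethyltetradecyl]cyclopentyl]butyl 4-methylbenzenesulfonate | COc1c(C)c(CC[C@@H](C)CCC[C@@H](C)CCC[C@@H](C)CCC[C@@H]3CC[C@H]([C@H](C)CCOS(=O)(=O)c4ccc(C)cc4)C3)c(OC)c2ccccc12 | intermediate
35 | 1,4-dimethoxy-2-methyl-3-[(3S,7S,11R)-3,7,11-trimethyl-14-[(1R,3S)-3-[(2R)-6-methylheptan-2-yl]cyclopentyl]tetradecyl]naphthalene | COc1c(C)c(CC[C@@H](C)CCC[C@@H](C)CCC[C@@H](C)CCC[C@@H]3CC[C@H]([C@H](C)CCCC(C)C)C3)c(OC)c2ccccc12 | intermediate
36 | 2-methyl-3-[(3S,7S,11R)-3,7,11-trimethyl-14-[(1R,3S)-3-[(2R)-6-methylheptan-2-yl]cyclopentyl]tetradecyl]naphthalene-1,4-dione | CC1=C(CC[C@@H](C)CCC[C@@H](C)CCC[C@@H](C)CCC[C@@H]2CC[C@H]([C@H](C)CCCC(C)C)C2)C(=O)c2ccccc2C1=O | target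

**Step count**
Total: 24 steps. Longest linear sequence: 14 steps (steps 1–9, then 20–24); the chain branch (steps 12–15, 17–19, then 20–24) is 12 steps long.

**Steps most likely to fail**

1. Step 1. Facial discrimination at Cd may be incomplete and γ-addition may compete, so that 3 would be enantiomerically impure and mixed with the 1,2-diester; every later compound would then carry an inseparable diastereomer. A salt of acid 5 with an enantiopure amine could be recrystallised as a first remedy. Fallback: it sets out from none of the numbered compounds, replaces steps 1–3 and comes back at 5. The purchased meso anhydride (1R,5S)-3-oxabicyclo[3.2.1]octane-2,4-dione F1 would be opened with ethanol in the presence of a cinchona alkaloid catalyst (desymmetrising alcoholysis, quinidine- or quinine-derived catalyst chosen for the sense), which should give the cis hemiester 5 directly.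

2. Step 2. Hydrogen may be delivered to both ring faces because the Cd ester is remote from the alkene, which would give some trans diester that is hard to remove. Fallback: it sets out from 3 and comes back at 4. LiOH in THF/H2O at 0 °C would hydrolyse only the conjugated ethyl ester to (4S)-4-(tert-butoxycarbonyl)cyclopent-1-ene-1-carboxylic acid F2. Hydrogenation of this acid with H2 and Ru(OAc)2[(S)-BINAP] or its antipode in MeOH (carboxylate-bound, catalyst-controlled asymmetric hydrogenation) would set Ca independently of the ring bias and give (1R,3S)-3-(tert-butoxycarbonyl)cyclopentane-1-carboxylic acid F3. EtI and K2CO3 in DMF would then return 4.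

3. Step 7. With Cd next to the prochiral carbon, ligand and substrate may oppose each other (mismatched pairing), so that hydride transfer loses facial selectivity at Cx; any (Z)-enoate left in 10 would add the wrong epimer. Fallback: it sets out from 10 and comes back at 11. The trisubstituted enoate would be hydrogenated with H2 and a cationic iridium phosphine–oxazoline complex [Ir(cod)(L)][B(C6H3(CF3)2)4] in CH2Cl2, where coordination of the olefin to the metal, and not a conjugate hydride addition, decides the face; no new compound is involved.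

**Further compounds**
F1 | step 1 | (1R,5S)-3-oxabicyclo[3.2.1]octane-2,4-dione | O=C3[C@@H]1CC[C@H](C(=O)O3)C1
F2 | step 2 | (4S)-4-(tert-butoxycarbonyl)cyclopent-1-ene-1-carboxylic acid | OC(=O)C1=CC[C@H](C(=O)OC(C)(C)C)C1
F3 | step 2 | (1R,3S)-3-(tert-butoxycarbonyl)cyclopentane-1-carboxylic acid | OC(=O)[C@@H]1CC[C@H](C(=O)OC(C)(C)C)C1
F0 | step 7 | none | none
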